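Start from the end of the run. Late on, what has not reacted leans towards the dormant form, 13 to one at balance, and it comes back first-order. The time in which the dormant form halves, if nothing falls back in, is the forward constant of that step divided into its equilibrium constant, times ln(2). I call this the release half-life, 2.00 min. Your run lasts 1.25 such half-lives, so the question becomes how much gets parked before the enzyme catches up.

the same everywhere: enzyme 2.0 µM; time 2.5 min
- grey: starting material 20 mM; second substrate 20.0 mM (fed, over 30 s); all else is in the flask from the start; the feed brings no volume worth counting
- violet: starting material 20 mM; second substrate 20.0 mM; everything together at the start
- blue: starting material 20 mM (fed, over 30 s); second substrate 20.0 mM; all else is in the flask from the start; the feed brings no volume worth counting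

    starting material + enzyme ⇌ complex A (K1 = 4200 M⁻¹, k1 = 2.2 × 10⁶ M⁻¹ s⁻¹)
    complex A → enzyme + target (k2 = 110 s⁻¹)
    second substrate + enzyme ⇌ complex B (K3 = 56 M⁻¹, k3 = 75000 M⁻¹ s⁻¹)
    complex B → enzyme + second product (k4 = 260 s⁻¹)
    starting material ⇌ dormant form (K5 = 13, k5 = 0.075 s⁻¹)
    starting material → uncatalysed product (k6 = 0.0067 s⁻¹)

* the best flask by amount of target, in percent of the starting material charged; "all alike" if 1.5 percentage points covers them all (grey / violet / blue / all alike)
* amount of target at the end, in percent of the starting material charged, grey
* amount of target at the end, in percent of the starting material charged, violet
* amount of target at the end, in percent of the starting material charged, blue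

Here is the run in slow motion, as I reckon it, leaving the second substrate out. Its binding constant times charge is 1.1, against 84 for the starting material.

First instants, violet: I take the enzyme as flat out at 0.220 mM s⁻¹, while parking and the uncatalysed step together remove starting material at 0.0817 s⁻¹. Integrating that constant draw plus first-order loss, the free starting material reaches zero in this reckoning, though not in a real flask, after the logarithm of one plus charge times loss constant over enzyme speed, divided by the loss constant: 26.1 s. By this estimate that burst makes 28.7% of the charge as target and parks 65.5%.

Middle: release starts at 0.0755 mM s⁻¹, below the enzyme's speed, so release is now the rate-limiting step.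

End: counting every released molecule as target, violet reaches 62.1%, and grey the same in this reckoning.

Blue, still by my reckoning: the feed of 0.667 mM s⁻¹ outruns the enzyme, leaving 5.00 mM of starting material when it stops. The burst then lasts 42.8 s, makes 47.1% and parks 48.5%, which gives 69.5%.

The forecast gave grey 58%, violet 57% and blue 63%, with blue best, holding that “a single charge is largely parked and later turnover is limited by its release”. My figures for violet and blue stand higher than its figures , though my gap between blue and violet, 7.4 percentage points, is close to its 6 points.

The flasks give grey 57.6%, violet 57.4% and blue 63.4%, so blue is best. Mean starting material over the first 30 s was 3.84 mM in blue against 6.33 mM in violet. From grey's 51.0% dormant form at 1.25 min, the release half-life leaves 33.1% at 2.50 min, and grey holds 35.2%. For blue with 12 mM of second substrate, the same clock on the share I reckoned parked leaves 26.2%, and that flask holds 29.9% dormant form with 64.4% target.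

Its constants are made up; the result is computed.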